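**Plan**

- Numbering used throughout: ring carbons C1–C10 with C10 = C(CH3)(OH) (methyl C14), C2 = CH(OH), C3=C4 (C4 carries C15H2OAc), C5 = CHOAc, C6 = lactone O–CH, C7, C8 = ester CH, C9; lactone carbons C11–C13.
- Retrosynthetic cuts, in order: C11=C13 (carried as CH–CH2NMe2); the C2/C10 diol (read as an isoxazoline); C1–C2 together with C10–O; C4–C5; the C8 ester C–O; C8–C9; C7–C8 and C11–C13.
- Forward: the lactone ring comes from a chiral-pool butenolide (C5, C6, C7, C11, C12). The chain is then extended at C7/C11, C8/C9, the C8 ester and C5/C4. The ten-membered carbocycle and an isoxazoline ring form together in the key step, followed by N–O cleavage, ketone reduction and unmasking of the methylene.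
- Stereochemistry: C6 from (S)-5-(hydroxymethyl)furan-2(5H)-one; C7 by anti conjugate addition; C8 by reagent-controlled allylboration; C5 by ligand-controlled Ni/Cr coupling; C10 by the facial selectivity of the cycloaddition; C2 by chelation-controlled reduction relayed from C10; both Z-alkenes from stereodefined alkenyl iodides.
- Enabling feature: the 1,3-diol C10(OH)(CH3)–C1H2–C2H(OH) next to the C3=C4 double bond is the reduced form of a 3-alkenyl-5-methyl-2-isoxazoline that bridges C2 and C10 of the ten-membered ring. It can therefore come from a nitrile oxide at C2 and a 2-methylallyl group (C9–C10(CH3)=C1H2).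

Key step: step 18

Remark: 7 and 13 are taken as purchasable. The chiral chromium ligand in step 15 is taken to be the enantiomer that leads to 5S; its antipode would be used if the sense proved opposite.

**Route**

Step 1
Reactants: 1 (E)-but-2-enal (crotonaldehyde)
Product: 2 (Z)-2-iodobut-2-enal
Conditions: I2, K2CO3, DMAP (cat.), THF/H2O 1:1, rt
Reagents that add atoms: iodine, II
Why: α-Iodination of an enal by addition–iodination–elimination (DMAP as Baylis–Hillman-type nucleophilic catalyst) should give the α-iodoenal with iodine cis to the methyl group, the geometry in which CHO and CH3 avoid each other.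

Step 2
Reactants: 2 (Z)-2-iodobut-2-enal
Product: 3 (Z)-2-iodobut-2-en-1-ol
Conditions: NaBH4, MeOH, 0 °C
Reagents that add atoms: none
Why: Borohydride 1,2-reduction of the aldehyde should leave the alkenyl iodide and its geometry untouched.

Step 3
Reactants: 3 (Z)-2-iodobut-2-en-1-ol
Product: 5 (Z)-2-(hydroxymethyl)but-2-enoic acid, via dilithio species 4 (not isolated)
Conditions: n-BuLi (1.0 equiv) then t-BuLi (2.1 equiv), Et2O, –78 °C; CO2; aq. HCl
Reagents that add atoms: carbon dioxide, O=C=O
Why: Iodine–lithium exchange on the lithium alkoxide gives a configurationally stable alkenyllithium whose carboxylation proceeds with retention, so the carboxyl group ends up cis to the methyl group (Z, angelate-type geometry).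

Step 4
Reactants: 5 (Z)-2-(hydroxymethyl)but-2-enoic acid
Product: 6 (Z)-2-(acetoxymethyl)but-2-enoic acid
Conditions: Ac2O, pyridine, DMAP (cat.), CH2Cl2, 0 °C; aq. work-up
Reagents that add atoms: acetic anhydride, CC(=O)OC(C)=O
Why: O-Acetylation of the primary alcohol under mild base should not isomerise the Z-enoic acid, and any mixed anhydride is hydrolysed on aqueous work-up.

Step 5
Reactants: 7 4-[(tert-butyldimethylsilyl)oxy]but-2-yn-1-ol
Product: 9 (Z)-4-[(tert-butyldimethylsilyl)oxy]-3-iodobut-2-en-1-ol, via vinylalanate 8 (not isolated)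
Conditions: NaAlH2(OCH2CH2OMe)2, THF, 0 °C; then I2, –78 °C
Reagents that add atoms: iodine, II
Why: Hydroxyl-directed trans-hydroalumination of the propargylic alcohol delivers hydride to the proximal and aluminium to the distal alkyne carbon, and iodinolysis with retention gives the Z-iodoalkene with iodine cis to the CH2OH group.

Step 6
Reactants: 9 (Z)-4-[(tert-butyldimethylsilyl)oxy]-3-iodobut-2-en-1-ol
Product: 10 (Z)-4-[(tert-butyldimethylsilyl)oxy]-3-iodobut-2-enal
Conditions: MnO2, CH2Cl2, rt
Reagents that add atoms: none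
Why: Allylic oxidation with MnO2 stops at the aldehyde and should not isomerise the trisubstituted iodoalkene.

Step 7
Reactants: 10 (Z)-4-[(tert-butyldimethylsilyl)oxy]-3-iodobut-2-enal
Product: 12 (Z)-2-iodo-4,4-dimethoxybut-2-en-1-ol, via silyl acetal 11 (not isolated)
Conditions: HC(OMe)3, MeOH, camphorsulfonic acid (cat.), rt
Reagents that add atoms: trimethyl orthoformate, COC(OC)OC; methanol, CO
Why: Acid-catalysed acetalisation with orthoformate protects C2 at the aldehyde oxidation level, and the same acidic methanol removes the primary silyl ether by methanolysis, the freed C15 hydroxyl being trans to the acetal and unable to cyclise onto it.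

Step 8
Reactants: 13 (S)-5-(hydroxymethyl)furan-2(5H)-one
Product: 14 (S)-5-{[(tert-butyldimethylsilyl)oxy]methyl}furan-2(5H)-one
Conditions: TBSCl, imidazole, DMF, 0 °C → rt
Reagents that add atoms: tert-butyldimethylsilyl chloride, CC(C)(C)[Si](C)(C)Cl
Why: Standard silylation of the primary alcohol gives the bulky C5 substituent that will shield one face of the butenolide.

Step 9
Reactants: 14 (S)-5-{[(tert-butyldimethylsilyl)oxy]methyl}furan-2(5H)-one
Product: 16 (3R,4S,5S)-5-{[(tert-butyldimethylsilyl)oxy]methyl}-3-[(dimethylamino)methyl]-4-(1,3-dithian-2-yl)oxolan-2-one, via lithium enolate 15 (not isolated)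
Conditions: 1,3-dithiane, n-BuLi, THF/HMPA, –78 °C; 14; then CH2=NMe2+ I–, –78 → 0 °C
Reagents that add atoms: 1,3-dithiane, C1CSCSC1; N,N-dimethylmethyleneiminium iodide, C=[N+](C)C.[I-]
Why: Tandem conjugate addition–Mannich reaction: 2-lithio-1,3-dithiane adds 1,4 (HMPA) anti to the C5 silyloxymethyl group, which sets C7, and the lactone enolate is aminomethylated anti to the new dithianyl group, which installs C13 as a masked methylene (the C11 configuration is of no consequence).

Step 10
Reactants: 16 (the dithianyl lactone)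
Product: 17 (2S,3S,4R)-2-{[(tert-butyldimethylsilyl)oxy]methyl}-4-[(dimethylamino)methyl]-5-oxooxolane-3-carbaldehyde
Conditions: PhI(OCOCF3)2, CF3CO2H (1 equiv), MeCN/H2O 9:1, 0 °C; cold NaHCO3 work-up
Reagents that add atoms: water, O
Why: Oxidative dithiane hydrolysis with the hypervalent iodine reagent frees the C8 aldehyde within minutes while the amine is protonated, so neither amine oxidation nor base-induced β-elimination of the lactone carboxylate should intervene.

Step 11
Reactants: 17 (the C8 aldehyde)
Product: 18 (3R,4R,5S)-5-{[(tert-butyldimethylsilyl)oxy]methyl}-3-[(dimethylamino)methyl]-4-[(1R)-1-hydroxy-3-methylbut-3-en-1-yl]oxolan-2-one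
Conditions: (+)-Ipc2BOMe, CH2=C(CH3)CH2MgCl, Et2O, –78 °C → rt; then 17, –78 °C; 8-hydroxyquinoline work-up
Reagents that add atoms: 2-methylallylmagnesium chloride, CC(=C)C[Mg]Cl
Why: Brown asymmetric allylboration: the B-(2-methylallyl)diisopinocampheylborane derived from (–)-α-pinene adds through a closed chair transition state under reagent control and should give the 8R carbinol, the non-oxidative work-up sparing lactone and amine.

Step 12
Reactants: 18 (the C8 alcohol); 6 (Z)-2-(acetoxymethyl)but-2-enoic acid
Product: 20 C8 (Z)-2-(acetoxymethyl)but-2-enoate of 18, via mixed anhydride 19 (not isolated)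
Conditions: 6, 2,4,6-trichlorobenzoyl chloride, Et3N, toluene, rt; then 18, DMAP, rt
Reagents that add atoms: none
Why: Yamaguchi esterification acylates the hindered C8 hydroxyl, the only free OH present, under conditions known to preserve angelate-type Z geometry.

Step 13
Reactants: 20 (the C8 ester with C5 silyl ether)
Product: 21 the corresponding primary alcohol (C5–OH)
Conditions: HF·pyridine, pyridine, THF, 0 °C
Reagents that add atoms: none
Why: Fluoride-mediated desilylation removes the primary silyl ether without touching the esters or the lactone.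

Step 14
Reactants: 21 (the C5 alcohol)
Product: 22 the C5 aldehyde
Conditions: Dess–Martin periodinane, NaHCO3, CH2Cl2, 0 °C → rt
Reagents that add atoms: none
Why: Dess–Martin oxidation under buffered non-basic conditions should give the α-acyloxy aldehyde without epimerising C6, and the crude aldehyde is used at once.

Step 15
Reactants: 22 (the C5 aldehyde); 12 (Z)-2-iodo-4,4-dimethoxybut-2-en-1-ol
Product: 23 the (5S)-allylic alcohol carrying the (Z)-C4(CH2OH)=C3H–C2H(OMe)2 unit
Conditions: CrCl2, NiCl2 (cat.), chiral sulfonamide–oxazoline ligand, Et3N, THF, rt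
Reagents that add atoms: none
Why: Nozaki–Hiyama–Kishi coupling: the alkenylchromium species formed from 12 with retention of alkene geometry adds only to the aldehyde (free hydroxyl, acetal, esters, lactone and amine are tolerated), the chiral chromium ligand is relied on to direct attack to the face that gives 5S (C5–O syn to C6–O), and the crude diol is acetylated without exposure to acid.

Step 16
Reactants: 23 (the C5,C15 diol)
Product: 24 the C5,C15 diacetate
Conditions: Ac2O, pyridine, DMAP (cat.), CH2Cl2, 0 °C
Reagents that add atoms: acetic anhydride, CC(=O)OC(C)=O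
Why: Acetylation of the secondary C5 and primary C15 hydroxyls installs both ring-bound acetates and removes the hydroxyl that could cyclise onto the Z-disposed acetal.

Step 17
Reactants: 24 (the diacetate acetal)
Product: 26 the (Z)-enal aldoxime at C2, via enal 25 (not isolated)
Conditions: NH2OH·HCl, THF/H2O 4:1, rt; then NaOAc
Reagents that add atoms: hydroxylamine hydrochloride, [NH3+]O.[Cl-]
Why: The acidic hydroxylamine salt hydrolyses the allylic dimethyl acetal and the Z-enal is trapped at once as its aldoxime (oxime formation) before it can isomerise.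

Step 18
Reactants: 26 (the aldoxime)
Product: 28 the bridged isoxazoline: ten-membered carbocycle C1–C10 with an O–N bridge from C10 to C2 (C2=N) and 10S configuration, via nitrile oxide 27 (not isolated)
Conditions: PhI(OAc)2, CF3CO2H (1.2 equiv), MeOH/CH2Cl2, slow addition of 26, ca. 1 mM, 0 °C → rt
Reagents that add atoms: none
Why: Oxidation of the aldoxime by the hypervalent iodine reagent gives the conjugated nitrile oxide 27, whose C2≡N–O dipole adds in a concerted [3+2] fashion across the electron-rich 1,1-disubstituted C10=C1 double bond of the 2-methylallyl group (intramolecular nitrile oxide–olefin cycloaddition, the closest known type being nitrile oxide macrocyclisations that give bridged isoxazolines). Two rings close at once: the ten-membered carbocycle by C2–C1 bond formation in the endo (bridged) mode, both alkene carbons ending inside the ring, and the five-membered isoxazoline by the accompanying C10–O bond, so the product is a bicyclo[7.2.1] system with O–N as the two-atom bridge. The only new stereocentre, C10, is fixed by the face of the alkene that meets the dipole: attack is expected on the face that places the O–N bridge on the side of the ring opposite to the C5 acetoxy, C7–C11 and C8 acyloxy substituents, which corresponds to 10S. Regioselectivity (oxygen to the more substituted C10, carbon to the terminal C1) is the normal electronic preference of nitrile oxides with 1,1-disubstituted alkenes and is what places the new C–C bond between C1 and C2. Chemoselectivity is secured by the substrate: C13 is masked as the protonated Mannich base, the trisubstituted electron-poor side-chain enoate is a poor dipolarophile, C3=C4 is conjugated to the dipole and cannot reach it, and the Z geometry of C3=C4 together with the trans-fused lactone folds the chain so that C2 and C1 lie close, while slow generation of the dipole at high dilution should suppress furoxan formation. The isoxazoline also masks the C2 and C10 oxygens until the last steps.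

Step 19
Reactants: 28 (the bridged isoxazoline)
Product: 30 the β-hydroxy enone (C2 ketone, C10 tertiary alcohol), via hydroxy imine 29 (not isolated)
Conditions: Mo(CO)6, MeCN/H2O 15:1, 80 °C
Reagents that add atoms: water, O
Why: Mo(CO)6 cleaves the weak N–O bond reductively and the β-hydroxy imine is hydrolysed in the wet solvent (reductive isoxazoline opening), neutral conditions that should spare the acetates, the enoate and the Mannich base and leave C10 untouched.

Step 20
Reactants: 30 (the β-hydroxy enone)
Product: 32 the C2,C10 syn-diol still carrying the C13 dimethylamino group, via diethylborinate 31 (not isolated)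
Conditions: Et2BOMe, THF/MeOH 4:1, –78 °C; NaBH4; MeOH work-up
Reagents that add atoms: none
Why: Narasaka–Prasad reduction: the C10 borinate chelates the C2 ketone, this chelate must bridge C10 and C2 on one ring face, and external hydride therefore attacks C2 from the other face to give the 1,3-syn diol (2R) by 1,2-reduction without touching the esters.

Step 21
Reactants: 32 (the amino diol)
Product: 34 the target CNP0126757.1, via ammonium iodide 33 (not isolated)
Conditions: MeI, acetone, rt; then aq. NaHCO3, EtOAc, rt
Reagents that add atoms: none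
Why: Quaternisation of the Mannich base and bicarbonate-induced E1cB loss of trimethylamine (Hofmann-type elimination of a β-ammonio lactone) should unveil the C11=C13 methylene under conditions too mild to affect the acetates, the free diol or the Z-enoate.

**Compound list**

1 | (E)-but-2-enal (crotonaldehyde) | C/C=C/C=O | starting material
2 | (Z)-2-iodobut-2-enal | C/C=C(\I)C=O | intermediate
3 | (Z)-2-iodobut-2-en-1-ol | C/C=C(\I)CO | intermediate
4 | lithium (E)-2-lithiobut-2-en-1-olate | C/C=C(\[Li])CO[Li] | intermediate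
5 | (Z)-2-(hydroxymethyl)but-2-enoic acid | C/C=C(\C(=O)O)CO | intermediate
6 | (Z)-2-(acetoxymethyl)but-2-enoic acid | C/C=C(\C(=O)O)COC(C)=O | intermediate
7 | 4-[(tert-butyldimethylsilyl)oxy]but-2-yn-1-ol | OCC#CCO[Si](C)(C)C(C)(C)C | starting material
8 | sodium cyclic alkenylalanate from trans-hydroalumination of 7 | [Na+].COCCO[Al-]1(OCCOC)OCC=C1CO[Si](C)(C)C(C)(C)C | intermediate
9 | (Z)-4-[(tert-butyldimethylsilyl)oxy]-3-iodobut-2-en-1-ol | OC/C=C(\I)CO[Si](C)(C)C(C)(C)C | intermediate
10 | (Z)-4-[(tert-butyldimethylsilyl)oxy]-3-iodobut-2-enal | O=C/C=C(\I)CO[Si](C)(C)C(C)(C)C | intermediate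
11 | tert-butyl{[(Z)-2-iodo-4,4-dimethoxybut-2-en-1-yl]oxy}dimethylsilane | COC(OC)/C=C(\I)CO[Si](C)(C)C(C)(C)C | intermediate
12 | (Z)-2-iodo-4,4-dimethoxybut-2-en-1-ol | COC(OC)/C=C(\I)CO | intermediate
13 | (S)-5-(hydroxymethyl)furan-2(5H)-one | O=C1O[C@H](CO)C=C1 | starting material
14 | (S)-5-{[(tert-butyldimethylsilyl)oxy]methyl}furan-2(5H)-one | O=C1O[C@H](CO[Si](C)(C)C(C)(C)C)C=C1 | intermediate
15 | lithium enolate of the trans conjugate adduct of 14 with 1,3-dithiane | C1=C(O[Li])O[C@H](CO[Si](C)(C)C(C)(C)C)[C@H]1C2SCCCS2 | intermediate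
16 | (3R,4S,5S)-5-{[(tert-butyldimethylsilyl)oxy]methyl}-3-[(dimethylamino)methyl]-4-(1,3-dithian-2-yl)oxolan-2-one | CN(C)C[C@@H]1C(=O)O[C@H](CO[Si](C)(C)C(C)(C)C)[C@H]1C2SCCCS2 | intermediate
17 | (2S,3S,4R)-2-{[(tert-butyldimethylsilyl)oxy]methyl}-4-[(dimethylamino)methyl]-5-oxooxolane-3-carbaldehyde | CN(C)C[C@@H]1C(=O)O[C@H](CO[Si](C)(C)C(C)(C)C)[C@H]1C=O | intermediate
18 | (3R,4R,5S)-5-{[(tert-butyldimethylsilyl)oxy]methyl}-3-[(dimethylamino)methyl]-4-[(1R)-1-hydroxy-3-methylbut-3-en-1-yl]oxolan-2-one | CN(C)C[C@@H]1C(=O)O[C@H](CO[Si](C)(C)C(C)(C)C)[C@H]1[C@H](O)CC(C)=C | intermediate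
19 | (Z)-2-(acetoxymethyl)but-2-enoic 2,4,6-trichlorobenzoic anhydride | C/C=C(\C(=O)OC(=O)c1c(Cl)cc(Cl)cc1Cl)COC(C)=O | intermediate
20 | C8 (Z)-2-(acetoxymethyl)but-2-enoate of 18 (C5 silyl ether kept) | CN(C)C[C@@H]1C(=O)O[C@H](CO[Si](C)(C)C(C)(C)C)[C@H]1[C@H](OC(=O)/C(=C\C)COC(C)=O)CC(C)=C | intermediate
21 | desilylated 20 (primary C5 alcohol) | CN(C)C[C@@H]1C(=O)O[C@H](CO)[C@H]1[C@H](OC(=O)/C(=C\C)COC(C)=O)CC(C)=C | intermediate
22 | C5 aldehyde from 21 | CN(C)C[C@@H]1C(=O)O[C@H](C=O)[C@H]1[C@H](OC(=O)/C(=C\C)COC(C)=O)CC(C)=C | intermediate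
23 | (5S)-allylic alcohol from 22 and 12 (free C5 and C15 hydroxyls, Z-C3=C4, C2 dimethyl acetal) | CN(C)C[C@@H]1C(=O)O[C@H]([C@@H](O)/C(CO)=C\C(OC)OC)[C@H]1[C@H](OC(=O)/C(=C\C)COC(C)=O)CC(C)=C | intermediate
24 | C5,C15 diacetate of 23 | CN(C)C[C@@H]1C(=O)O[C@H]([C@@H](OC(C)=O)/C(COC(C)=O)=C\C(OC)OC)[C@H]1[C@H](OC(=O)/C(=C\C)COC(C)=O)CC(C)=C | intermediate
25 | (Z)-enal (C2 aldehyde) from 24 | CN(C)C[C@@H]1C(=O)O[C@H]([C@@H](OC(C)=O)/C(COC(C)=O)=C\C=O)[C@H]1[C@H](OC(=O)/C(=C\C)COC(C)=O)CC(C)=C | intermediate
26 | (E)-aldoxime of 25 | CN(C)C[C@@H]1C(=O)O[C@H]([C@@H](OC(C)=O)/C(COC(C)=O)=C\C=N\O)[C@H]1[C@H](OC(=O)/C(=C\C)COC(C)=O)CC(C)=C | intermediate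
27 | nitrile oxide from 26 | CN(C)C[C@@H]1C(=O)O[C@H]([C@@H](OC(C)=O)/C(COC(C)=O)=C\C#[N+][O-])[C@H]1[C@H](OC(=O)/C(=C\C)COC(C)=O)CC(C)=C | intermediate
28 | bridged isoxazoline: ten-membered carbocycle with O–N bridge C10→C2, (10S), 5,15-diacetate, C8 ester, 6,12-lactone, 13-dimethylamino | CN(C)C[C@@H]1C(=O)O[C@H]2[C@H]1[C@H](OC(=O)/C(=C\C)COC(C)=O)C[C@@]3(C)ON=C(C3)/C=C(/COC(C)=O)[C@@H]2OC(C)=O | intermediate
29 | β-hydroxy imine (C2=NH, C10–OH) from N–O cleavage of 28 | CN(C)C[C@@H]1C(=O)O[C@H]2[C@H]1[C@H](OC(=O)/C(=C\C)COC(C)=O)C[C@@](C)(O)CC(=N)/C=C(/COC(C)=O)[C@@H]2OC(C)=O | intermediate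
30 | β-hydroxy enone (C2 ketone, C10–OH) | CN(C)C[C@@H]1C(=O)O[C@H]2[C@H]1[C@H](OC(=O)/C(=C\C)COC(C)=O)C[C@@](C)(O)CC(=O)/C=C(/COC(C)=O)[C@@H]2OC(C)=O | intermediate
31 | C10 diethylborinate of 30 | CN(C)C[C@@H]1C(=O)O[C@H]2[C@H]1[C@H](OC(=O)/C(=C\C)COC(C)=O)C[C@@](C)(OB(CC)CC)CC(=O)/C=C(/COC(C)=O)[C@@H]2OC(C)=O | intermediate
32 | 13-(dimethylamino)-11,13-dihydro derivative of the target (2R,10S syn-diol) | CN(C)C[C@@H]1C(=O)O[C@H]2[C@H]1[C@H](OC(=O)/C(=C\C)COC(C)=O)C[C@@](C)(O)C[C@@H](O)/C=C(/COC(C)=O)[C@@H]2OC(C)=O | intermediate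
33 | trimethylammonium iodide of 32 | C[N+](C)(C)C[C@@H]1C(=O)O[C@H]2[C@H]1[C@H](OC(=O)/C(=C\C)COC(C)=O)C[C@@](C)(O)C[C@@H](O)/C=C(/COC(C)=O)[C@@H]2OC(C)=O.[I-] | intermediate
34 | CNP0126757.1 | C=C1C(=O)O[C@H]2[C@H]1[C@H](OC(=O)/C(=C\C)COC(C)=O)C[C@@](C)(O)C[C@@H](O)/C=C(/COC(C)=O)[C@@H]2OC(C)=O | target

**Step count and risks**

Total step count: 21 (steps 1–4 side-chain acid, steps 5–7 alkenyl iodide, steps 8–21 main line). Longest linear sequence: 14 steps (13 → 34, steps 8–21).

Steps most likely to fail:

1. Step 18. The ten-membered ring closure may be slower than dimerisation of the nitrile oxide or intermolecular cycloaddition, and the dipole may add to the wrong face of C10=C1. The fallback forms the isoxazoline first and closes the ring at C4–C5 instead. It sets out from 10 and 21. Aldehyde 10 is converted with NH2OH·HCl/NaOAc into (1E,2Z)-4-[(tert-butyldimethylsilyl)oxy]-3-iodobut-2-enal oxime F1. Its nitrile oxide (PhI(OAc)2) is added intermolecularly to the 2-methylallyl group of 21 to give the acyclic isoxazoline alcohol F2, whose C10 epimers would be separated by chromatography. Dess–Martin oxidation gives the isoxazoline aldehyde F3. An intramolecular Ni/Cr coupling (CrCl2, NiCl2 cat., high dilution) closes the ring to the macrocyclic C5 alcohol F4. HF·pyridine gives the C5,C15 diol F5, and acetylation (Ac2O, pyridine) returns to the route at 28.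

2. Step 15. Facial selectivity at C5 may be poor because ligand control opposes the intrinsic (Felkin-type) preference of the α-acyloxy aldehyde, and the Z-hydroxy acetal may cyclise during coupling. The fallback sets out from 22 and 12 and runs the coupling with the antipodal ligand, so that ligand and substrate preferences reinforce each other and give the 5R allylic alcohol F6. A Mitsunobu reaction with acetic acid (PPh3, DIAD) then esterifies the primary C15 hydroxyl and inverts C5, returning to the route at 24.

3. Step 11. The β-acyloxy aldehyde may lose the lactone carboxylate by β-elimination assisted by the internal amine, or the allylborane may be retarded by amine coordination so that conversion and selectivity fall. The fallback makes the C8 carbinol by reduction instead of addition and sets out from 14. 1,3-Dithiane is alkylated (n-BuLi, 3-chloro-2-methylpropene) to 2-(2-methylprop-2-en-1-yl)-1,3-dithiane F7. Its lithio derivative is used in the tandem conjugate addition–aminomethylation of 14 to give the dithioketal lactone F8. Hydrolysis with PhI(OCOCF3)2 gives the C8 ketone F9. Reagent-controlled reduction with the appropriate CBS oxazaborolidine and catecholborane returns to the route at 18.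

**Further compounds**

F1 | step 18 | (1E,2Z)-4-[(tert-butyldimethylsilyl)oxy]-3-iodobut-2-enal oxime | O/N=C/C=C(\I)CO[Si](C)(C)C(C)(C)C
F2 | step 18 | acyclic isoxazoline alcohol from F1 and 21 (C10 as in 28, C5–OH, alkenyl iodide, C15 silyl ether) | CN(C)C[C@@H]1C(=O)O[C@H](CO)[C@H]1[C@H](OC(=O)/C(=C\C)COC(C)=O)C[C@]2(C)CC(=NO2)/C=C(\I)CO[Si](C)(C)C(C)(C)C
F3 | step 18 | isoxazoline aldehyde (C5 aldehyde of F2) | CN(C)C[C@@H]1C(=O)O[C@H](C=O)[C@H]1[C@H](OC(=O)/C(=C\C)COC(C)=O)C[C@]2(C)CC(=NO2)/C=C(\I)CO[Si](C)(C)C(C)(C)C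
F4 | step 18 | macrocyclic isoxazoline with free C5 hydroxyl and C15 silyl ether | CN(C)C[C@@H]1C(=O)O[C@H]2[C@H]1[C@H](OC(=O)/C(=C\C)COC(C)=O)C[C@@]3(C)ON=C(C3)/C=C(/CO[Si](C)(C)C(C)(C)C)[C@@H]2O
F5 | step 18 | macrocyclic isoxazoline C5,C15 diol | CN(C)C[C@@H]1C(=O)O[C@H]2[C@H]1[C@H](OC(=O)/C(=C\C)COC(C)=O)C[C@@]3(C)ON=C(C3)/C=C(/CO)[C@@H]2O
F6 | step 15 | (5R)-epimer of 23 | CN(C)C[C@@H]1C(=O)O[C@H]([C@H](O)/C(CO)=C\C(OC)OC)[C@H]1[C@H](OC(=O)/C(=C\C)COC(C)=O)CC(C)=C
F7 | step 11 | 2-(2-methylprop-2-en-1-yl)-1,3-dithiane | CC(=C)CC1SCCCS1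
F8 | step 11 | dithioketal lactone: 16 with a 2-methylallyl group on the dithiane carbon | CN(C)C[C@@H]1C(=O)O[C@H](CO[Si](C)(C)C(C)(C)C)[C@H]1C2(CC(C)=C)SCCCS2
F9 | step 11 | C8 ketone: 4-(3-methylbut-3-enoyl) lactone | CN(C)C[C@@H]1C(=O)O[C@H](CO[Si](C)(C)C(C)(C)C)[C@H]1C(=O)CC(C)=C
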